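Target 30 ⇐ 3β,8β-diol 23 ⇐ eudesma-4,11(13)-dien-3-one 20 ⇐ ring-A 1,4-diene 18 ⇐ 5α-hydroxy-eudesma-1,11(13)-diene 17; the late work only adjusts the oxygen functions at C3, C8 and C12.
Key disconnection, 17 ⇒ 14: transannular carbonyl-ene bond C5–C10 (hydrogen from C2 to oxygen, C1=C2 left behind), then oxy-Cope bond C2–C3, which leads back to a 1-isopropenyl-2-methyl-2-vinylcyclohexanol.
Feature used: ring B (C5, C6, C7, C8, C9, C10) with its C10 methyl, C7 three-carbon branch and C8 oxygen is an oxidised carvone; ring A (C10, C1, C2, C3, C4, C5) is a C10 vinyl group (C1, C2) and a C5 isopropenyl group (C3, C4, C15) joined tail to tail at C2–C3, the ring-fusion bond C5–C10 being broken and re-made on the way.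
14 ⇒ (R)-carvone 1: C12 oxygen by allylic chlorination, C8 oxygen by γ-hydroxylation of the enone, C10 vinyl by reductive aldol reaction and dehydration, C5 isopropenyl by organocerium addition.
Ring order: ring B is bought with carvone, ring A is closed in step 9; C8 is carried as the equatorial 8α-silyl ether and turned into the axial 8β-acetate by oxidation and reduction once the axial C10 methyl is in place.

Key step: step 9

Remark: eudesmane numbering is used for every compound, also the monocyclic ones (carvone C1, C2, C3, C4, C5, C6 = C5, C10, C9, C8, C7, C6; C11 to C13 = side chain on C7, C12 its oxygenated carbon; C14 = methyl on C10; C15 = methyl on C4); β is the ring face that carries the C7 side chain.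
Remark: C5 and C10 of alcohol 14 both become trigonal in ketone 16, so their configuration in 14 only has to allow a chair oxy-Cope transition state with the isopropenyl group equatorial; the configuration drawn is the one that axial attack at C10 (step 6) and at C5 (step 8) should deliver.
Remark: the C8 silyloxy group is kept α (trans to the C7 branch), because two equatorial groups on ring B decide the face on which C10 is re-bonded in step 9, whereas an axial 8β group would oppose that control.
Remark: (E)-3-methylpent-2-enoic acid 24 is assumed to be purchased as the pure E isomer.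

Step 1
Reactants: 1 (R)-carvone
Product: 2 chlorocarvone (C12 chloride)
Conditions: Ca(OCl)2, CO2 (dry ice), CH2Cl2/H2O, 0 °C
Reagents that add atoms: calcium hypochlorite, [Ca+2].[O-]Cl.[O-]Cl
Why: HOCl, made in the flask from Ca(OCl)2 and CO2, chlorinates the electron-rich isopropenyl group by an ene-type allylic chlorination (the enone alkene is too electron-poor to react) and gives the 2-(chloromethyl)vinyl group, and the C7 stereocentre is not involved.

Step 2
Reactants: 2 chlorocarvone (C12 chloride)
Product: 4 hydroxycarvone (C12 alcohol), via allylic acetate 3 (not isolated)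
Conditions: KOAc, NaI (cat.), DMF, 60 °C; then K2CO3 (cat.), MeOH, 0 °C → rt
Reagents that add atoms: potassium acetate, CC(=O)[O-].[K+]
Why: SN2 displacement of the primary allylic chloride by acetate and K2CO3-catalysed transesterification in methanol free the C12 alcohol under conditions too mild to move either alkene or to touch C7.

Step 3
Reactants: 4 hydroxycarvone (C12 alcohol)
Product: 5 C12 TBDPS ether of hydroxycarvone
Conditions: TBDPSCl, imidazole, CH2Cl2, rt
Reagents that add atoms: tert-butyl(chloro)diphenylsilane, CC(C)(C)[Si](Cl)(c1ccccc1)c1ccccc1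
Why: Standard silylation of the primary alcohol, the TBDPS ether being chosen because it withstands hydride, organocerium, KH, heat and acidic methanol and is removed by fluoride in step 18.

Step 4
Reactants: 5 C12 TBDPS ether of hydroxycarvone
Product: 7 trans-8α-hydroxy enone, via silyl dienol ether 6 (not isolated)
Conditions: MeMgBr, FeCl3 (cat.), Et2O, −20 °C; Me3SiCl, Et3N, DMPU; then mCPBA, CH2Cl2, −20 °C; 1 M HCl, THF, 0 °C
Reagents that add atoms: mCPBA (3-chloroperbenzoic acid), OOC(=O)c1cccc(Cl)c1
Why: Kharasch-type deprotonation (MeMgBr with catalytic FeCl3) gives the thermodynamic, linearly conjugated dienolate (C5–O, C5=C10, C9=C8) and vinylogous Rubottom oxidation of its silyl ether takes place at the γ,δ-alkene because the α-carbon C10 is fully substituted, the peracid approaching C8 anti to the neighbouring C7 branch so that the new hydroxyl is 8α (trans).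

Step 5
Reactants: 7 trans-8α-hydroxy enone
Product: 8 bis-silyl enone (8α-OTBS)
Conditions: TBSCl, imidazole, DMF, rt
Reagents that add atoms: tert-butyl(chloro)dimethylsilane, CC(C)(C)[Si](C)(C)Cl
Why: Standard silylation of the secondary allylic alcohol, a TBS ether being chosen because acidic methanol removes it in step 13 in the presence of the primary TBDPS ether.

Step 6
Reactants: 8 bis-silyl enone (8α-OTBS); 9 acetaldehyde
Product: 11 aldol adduct (10β-hydroxyethyl ketone), via lithium enolate 10 (not isolated)
Conditions: LiBH(s-Bu)3, THF, −78 °C; 9, −78 °C; AcOH quench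
Reagents that add atoms: acetaldehyde, CC=O
Why: Conjugate hydride addition of LiBH(s-Bu)3 gives the C10 enolate regiospecifically and its aldol addition to acetaldehyde (reductive aldol reaction) should occur by axial attack on the half-chair that keeps the trans C7 and C8 groups pseudo-equatorial, which puts the new C10–C1 bond β (cis to the C7 branch) and the methyl α, while the carbinol carbon forms as an epimer pair that is erased in step 7 and the C8 silyloxy group, γ to the enolate carbon, cannot be eliminated.

Step 7
Reactants: 11 aldol adduct (10β-hydroxyethyl ketone)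
Product: 12 vinyl ketone (10β-vinyl)
Conditions: Ph2S[OC(CF3)2Ph]2 (Martin sulfurane), CH2Cl2, 0 °C → rt
Reagents that add atoms: none
Why: Martin sulfurane dehydration of the secondary alcohol can only take a methyl hydrogen because C10 is quaternary, so the vinyl group forms without regiochemical choice and without the basic conditions that would cause retro-aldol cleavage.

Step 8
Reactants: 12 vinyl ketone (10β-vinyl); 13 isopropenylmagnesium bromide
Product: 14 dialkenylcyclohexanol (key-step precursor)
Conditions: CeCl3 (anhydrous), 13, THF, −78 °C; then 12, −78 → 0 °C; H2O quench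
Reagents that add atoms: isopropenylmagnesium bromide, C=C(C)[Mg]Br
Why: The organocerium reagent adds to the hindered ketone without enolising it and axial attack anti to the axial C10 vinyl group should give mainly the 5α-isopropenyl 5β-alcohol, but the facial selectivity is not critical because C5 becomes trigonal in step 9 and each epimer has only one accessible chair with gauche alkenyl groups, in which the isopropenyl group is equatorial.

Step 9
Reactants: 14 dialkenylcyclohexanol (key-step precursor)
Product: 17 hydroxy-eudesmadiene (5α-OH; key-step product), via potassium dienolate 15 (not isolated), via cyclodecenone 16 (not isolated)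
Conditions: KH, 18-crown-6, THF, 0 → 66 °C; AcOH, −78 °C → rt; then DBU (cat.), PhMe, 180 °C, base-washed sealed tube
Reagents that add atoms: none
Why: The potassium alkoxide of 14 undergoes an anion-accelerated oxy-Cope shift of the 1,5-diene C2=C1–C10–C5–C4=C3 (C2–C3 forms, C5–C10 breaks) through a chair transition state with the isopropenyl group equatorial on ring B, which gives the E-configured C1=C10 alkene of dienolate 15, and protonation gives cyclodec-5-enone 16, whose conformers equilibrate at room temperature and whose C4 epimers equilibrate under DBU. On heating, 16 undergoes a transannular carbonyl-ene reaction in which C10 bonds to C5 and a C2 hydrogen passes to the oxygen through a six-centre array (C5, O, H, C2, C1, C10), so that ring B is re-closed and ring A (C10, C1, C2, C3, C4, C5) is closed as a six-membered ring by a 1,6-transannular bond with the C1=C2 alkene left behind; the closest known reaction type is the tandem oxy-Cope/transannular ene reaction of 1,2-divinylcyclohexanols. In the ene transition state C6 is anti to C1 about the forming C5–C10 bond, so ring B is a chair with C1 equatorial and the C10 methyl axial, and only the chair that keeps the C7 side chain and the C8 silyloxy group equatorial is low in energy, which sets the C10 methyl β under Curtin–Hammett control. The carbonyl is attacked on the face that leaves the small oxygen axial and C4 equatorial (5α-OH, trans ring fusion), and C4 reacts as the epimer whose methyl points away from the C10 methyl (4α-methyl, 4β-hydrogen anti to the hydroxyl). The step needs bonding of C5 to C10 (six/six) and not to the less substituted C1 (five/seven), which is secured by the geometry left by the Cope shift, in which C5 and C10 are the atoms that have just separated and still face each other, and by base-washed glass and DBU, which exclude an acid-catalysed Prins-type closure at C1. The alkoxide is used because the alkenyl groups of the major C5 epimer are trans-diaxial and ring B must flip before rearranging, which in a neutral thermolysis would let retro-ene cleavage of the β-hydroxy alkene compete.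

Step 10
Reactants: 17 hydroxy-eudesmadiene (5α-OH; key-step product)
Product: 18 eudesma-1,4,11(13)-triene
Conditions: SOCl2, pyridine, −20 → 0 °C
Reagents that add atoms: none
Why: E2-type dehydration of the tertiary chlorosulfite in pyridine should remove the axial 4β-hydrogen, which is anti-periplanar to the axial C5–O bond, and give the tetrasubstituted C4=C5 alkene (Saytzeff orientation), which erases the C4 and C5 stereocentres.

Step 11
Reactants: 18 eudesma-1,4,11(13)-triene
Product: 19 eudesma-1,4,11(13)-trien-3-one
Conditions: (C5H5NH)2Cr2O7 (PDC), t-BuOOH, Celite, PhH, rt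
Reagents that add atoms: tert-butyl hydroperoxide, CC(C)(C)OO
Why: Allylic oxidation with t-BuOOH, mediated by the hexavalent chromium of PDC, attacks C3, the only doubly allylic CH2 group, and turns the cyclohexa-1,4-diene unit of ring A into the cross-conjugated 1,4-dien-3-one, a known outcome for 1,4-dienes with a quaternary carbon in the ring.

Step 12
Reactants: 19 eudesma-1,4,11(13)-trien-3-one
Product: 20 eudesma-4,11(13)-dien-3-one
Conditions: [(Ph3P)CuH]6, H2O, PhH, rt
Reagents that add atoms: none
Why: Conjugate reduction with Stryker's reagent delivers hydride to C1, the β-CH of the disubstituted enone arm, while the fully substituted β-carbon C5 and the isolated C11=C13 alkene do not react, and water protonates the copper enolate at C2 to give the 4-en-3-one.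

Step 13
Reactants: 20 eudesma-4,11(13)-dien-3-one
Product: 21 hydroxy enone (8α-OH free)
Conditions: CSA (cat.), MeOH/CH2Cl2, 0 °C → rt
Reagents that add atoms: none
Why: Acid-catalysed methanolysis cleaves the secondary TBS ether much faster than the primary TBDPS ether, which is the more acid-stable of the two silyl groups.

Step 14
Reactants: 21 hydroxy enone (8α-OH free)
Product: 22 eudesma-4,11(13)-diene-3,8-dione
Conditions: Dess–Martin periodinane, CH2Cl2, 0 °C
Reagents that add atoms: none
Why: Dess–Martin oxidation of the secondary alcohol runs under near-neutral conditions that should not enolise C7, whose equatorial β configuration is in any case the stable one.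

Step 15
Reactants: 22 eudesma-4,11(13)-diene-3,8-dione
Product: 23 eudesmadiene-3β,8β-diol
Conditions: NaBH4, CeCl3·7H2O, MeOH, −78 → −20 °C
Reagents that add atoms: none
Why: Luche reduction adds hydride 1,2 to the enone on the α-face, anti to the axial C10 methyl, to give the pseudo-equatorial 3β-alcohol, while at C8 the axial path is blocked by the syn-axial C10 methyl so that equatorial attack from the α-face gives the axial 8β-alcohol.

Step 16
Reactants: 23 eudesmadiene-3β,8β-diol; 24 (E)-3-methylpent-2-enoic acid
Product: 25 C3 enoate ester (8β-OH free)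
Conditions: 24 (slight excess), DCC, DMAP (cat.), CH2Cl2, 0 °C
Reagents that add atoms: (E)-3-methylpent-2-enoic acid, CC/C(C)=C/C(=O)O
Why: Steglich esterification with a slight excess of acid 24 should acylate only the allylic pseudo-equatorial 3β-hydroxyl, since the axial 8β-hydroxyl is syn-axial to the C10 methyl and flanked by the C7 branch, and carbodiimide activation at 0 °C avoids a ketene pathway that would deconjugate or isomerise the E-enoate.

Step 17
Reactants: 25 C3 enoate ester (8β-OH free)
Product: 26 C3 enoate C8 acetate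
Conditions: Ac2O, DMAP, pyridine, CH2Cl2, rt
Reagents that add atoms: acetic anhydride, CC(=O)OC(C)=O
Why: DMAP-catalysed acetylation converts the remaining hindered axial 8β-alcohol into the acetate with retention at C8.

Step 18
Reactants: 26 C3 enoate C8 acetate
Product: 27 C12 allylic alcohol
Conditions: Bu4NF, AcOH, THF, 0 °C → rt
Reagents that add atoms: none
Why: Fluoride cleaves the primary TBDPS ether, and buffering Bu4NF with AcOH prevents acetate migration from O8 to O12 and cleavage of the two esters.

Step 19
Reactants: 27 C12 allylic alcohol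
Product: 28 C12 enal
Conditions: MnO2, CH2Cl2, rt
Reagents that add atoms: none
Why: MnO2 oxidises only allylic alcohols, so the primary C12 alcohol gives the α-methylene aldehyde and nothing else reacts.

Step 20
Reactants: 28 C12 enal
Product: 29 C12 acrylic acid
Conditions: NaClO2, NaH2PO4, 2-methyl-2-butene, t-BuOH/H2O, 0 °C → rt
Reagents that add atoms: sodium chlorite, [Na+].[O-]Cl=O
Why: Pinnick oxidation converts the enal into the acrylic acid, 2-methyl-2-butene taking up the HOCl by-product so that the alkenes are not chlorinated.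

Step 21
Reactants: 29 C12 acrylic acid
Product: 30 target methyl ester
Conditions: Me3SiCHN2, MeOH/PhMe, 0 °C
Reagents that add atoms: trimethylsilyldiazomethane, C[Si](C)(C)C=[N+]=[N-]
Why: Esterification with trimethylsilyldiazomethane in methanol methylates the carboxylic acid under neutral conditions that leave the acetate, the enoate and the acrylate untouched and completes the target with 3S, 7R, 8R and 10R configuration.

Compound list
1 | (R)-(−)-carvone, (5R)-2-methyl-5-(prop-1-en-2-yl)cyclohex-2-en-1-one | CC1=CC[C@H](CC1=O)C(C)=C | starting material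
2 | (5R)-5-(3-chloroprop-1-en-2-yl)-2-methylcyclohex-2-en-1-one (chlorine on C12) | CC1=CC[C@H](CC1=O)C(=C)CCl | intermediate
3 | (5R)-5-(3-acetoxyprop-1-en-2-yl)-2-methylcyclohex-2-en-1-one (not isolated) | CC1=CC[C@H](CC1=O)C(=C)COC(C)=O | intermediate
4 | (5R)-5-(3-hydroxyprop-1-en-2-yl)-2-methylcyclohex-2-en-1-one | CC1=CC[C@H](CC1=O)C(=C)CO | intermediate
5 | (5R)-5-[3-(tert-butyldiphenylsilyloxy)prop-1-en-2-yl]-2-methylcyclohex-2-en-1-one | CC1=CC[C@H](CC1=O)C(=C)CO[Si](c1ccccc1)(c1ccccc1)C(C)(C)C | intermediate
6 | linear trimethylsilyl dienol ether of 5 (C5–OSiMe3, C5=C10, C8=C9; not isolated) | CC1=C(O[Si](C)(C)C)C[C@@H](C=C1)C(=C)CO[Si](c1ccccc1)(c1ccccc1)C(C)(C)C | intermediate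
7 | (4S,5R)-5-[3-(tert-butyldiphenylsilyloxy)prop-1-en-2-yl]-4-hydroxy-2-methylcyclohex-2-en-1-one (8α-OH, trans to the C7 branch) | CC1=C[C@H](O)[C@H](CC1=O)C(=C)CO[Si](c1ccccc1)(c1ccccc1)C(C)(C)C | intermediate
8 | 8α-tert-butyldimethylsilyl ether of 7 | CC1=C[C@H](O[Si](C)(C)C(C)(C)C)[C@H](CC1=O)C(=C)CO[Si](c1ccccc1)(c1ccccc1)C(C)(C)C | intermediate
9 | acetaldehyde | CC=O | starting material
10 | lithium enolate (C5–OLi, C5=C10) of the 9,10-dihydro derivative of 8 (not isolated) | [Li+].CC1=C([O-])C[C@H](C(=C)CO[Si](c2ccccc2)(c2ccccc2)C(C)(C)C)[C@@H](O[Si](C)(C)C(C)(C)C)C1 | intermediate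
11 | ring-B ketone with quaternary C10: 10β-(1-hydroxyethyl), 10α-methyl, 8α-OTBS, 7β side chain (both carbinol epimers) | CC(O)[C@@]1(C)C[C@H](O[Si](C)(C)C(C)(C)C)[C@H](CC1=O)C(=C)CO[Si](c1ccccc1)(c1ccccc1)C(C)(C)C | intermediate
12 | 10α-methyl-10β-vinyl ketone (8α-OTBS, 7β side chain) | C=C[C@@]1(C)C[C@H](O[Si](C)(C)C(C)(C)C)[C@H](CC1=O)C(=C)CO[Si](c1ccccc1)(c1ccccc1)C(C)(C)C | intermediate
13 | isopropenylmagnesium bromide | C=C(C)[Mg]Br | starting material
14 | elemane-type alcohol: 5β-hydroxy-5α-isopropenyl, 10α-methyl-10β-vinyl, 8α-OTBS, 7β-[3-(tert-butyldiphenylsilyloxy)prop-1-en-2-yl] | C=C[C@@]1(C)C[C@H](O[Si](C)(C)C(C)(C)C)[C@@H](C(=C)CO[Si](c2ccccc2)(c2ccccc2)C(C)(C)C)C[C@]1(O)C(C)=C | intermediate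
15 | potassium dienolate (C5–OK, C4=C5) of 16 with E-C1=C10 (not isolated) | [K+].[O-]/C1=C(C)\CC/C=C(C)/C[C@H](O[Si](C)(C)C(C)(C)C)[C@@H](C(=C)CO[Si](c2ccccc2)(c2ccccc2)C(C)(C)C)C1 | intermediate
16 | (1(10)E)-8α-(TBS-oxy)-12-(TBDPS-oxy)germacra-1(10),11(13)-dien-5-one, a cyclodec-5-enone (C4 epimers; not isolated) | O=C1C(C)CC/C=C(C)/C[C@H](O[Si](C)(C)C(C)(C)C)[C@@H](C(=C)CO[Si](c2ccccc2)(c2ccccc2)C(C)(C)C)C1 | intermediate
17 | 8α-(TBS-oxy)-12-(TBDPS-oxy)eudesma-1,11(13)-dien-5α-ol (4α-methyl, 10β-methyl, trans ring fusion) | C=C(CO[Si](c1ccccc1)(c1ccccc1)C(C)(C)C)[C@H]1C[C@@]2(O)[C@H](C)CC=C[C@]2(C)C[C@@H]1O[Si](C)(C)C(C)(C)C | intermediate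
18 | 8α-(TBS-oxy)-12-(TBDPS-oxy)eudesma-1,4,11(13)-triene | C=C(CO[Si](c1ccccc1)(c1ccccc1)C(C)(C)C)[C@H]1CC2=C(C)CC=C[C@]2(C)C[C@@H]1O[Si](C)(C)C(C)(C)C | intermediate
19 | 8α-(TBS-oxy)-12-(TBDPS-oxy)eudesma-1,4,11(13)-trien-3-one | C=C(CO[Si](c1ccccc1)(c1ccccc1)C(C)(C)C)[C@H]1CC2=C(C)C(=O)C=C[C@]2(C)C[C@@H]1O[Si](C)(C)C(C)(C)C | intermediate
20 | 8α-(TBS-oxy)-12-(TBDPS-oxy)eudesma-4,11(13)-dien-3-one | C=C(CO[Si](c1ccccc1)(c1ccccc1)C(C)(C)C)[C@H]1CC2=C(C)C(=O)CC[C@]2(C)C[C@@H]1O[Si](C)(C)C(C)(C)C | intermediate
21 | 8α-hydroxy-12-(TBDPS-oxy)eudesma-4,11(13)-dien-3-one | C=C(CO[Si](c1ccccc1)(c1ccccc1)C(C)(C)C)[C@H]1CC2=C(C)C(=O)CC[C@]2(C)C[C@@H]1O | intermediate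
22 | 12-(TBDPS-oxy)eudesma-4,11(13)-diene-3,8-dione | C=C(CO[Si](c1ccccc1)(c1ccccc1)C(C)(C)C)[C@H]1CC2=C(C)C(=O)CC[C@]2(C)CC1=O | intermediate
23 | 12-(TBDPS-oxy)eudesma-4,11(13)-diene-3β,8β-diol | C=C(CO[Si](c1ccccc1)(c1ccccc1)C(C)(C)C)[C@H]1CC2=C(C)[C@@H](O)CC[C@]2(C)C[C@H]1O | intermediate
24 | (E)-3-methylpent-2-enoic acid | CC/C(C)=C/C(=O)O | starting material
25 | 3β-[(E)-3-methylpent-2-enoyloxy]-12-(TBDPS-oxy)eudesma-4,11(13)-dien-8β-ol | C=C(CO[Si](c1ccccc1)(c1ccccc1)C(C)(C)C)[C@H]1CC2=C(C)[C@@H](OC(=O)/C=C(\C)CC)CC[C@]2(C)C[C@H]1O | intermediate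
26 | 8β-acetoxy-3β-[(E)-3-methylpent-2-enoyloxy]-12-(TBDPS-oxy)eudesma-4,11(13)-diene | C=C(CO[Si](c1ccccc1)(c1ccccc1)C(C)(C)C)[C@H]1CC2=C(C)[C@@H](OC(=O)/C=C(\C)CC)CC[C@]2(C)C[C@H]1OC(C)=O | intermediate
27 | 8β-acetoxy-3β-[(E)-3-methylpent-2-enoyloxy]eudesma-4,11(13)-dien-12-ol | C=C(CO)[C@H]1CC2=C(C)[C@@H](OC(=O)/C=C(\C)CC)CC[C@]2(C)C[C@H]1OC(C)=O | intermediate
28 | 8β-acetoxy-3β-[(E)-3-methylpent-2-enoyloxy]eudesma-4,11(13)-dien-12-al | C=C(C=O)[C@H]1CC2=C(C)[C@@H](OC(=O)/C=C(\C)CC)CC[C@]2(C)C[C@H]1OC(C)=O | intermediate
29 | 8β-acetoxy-3β-[(E)-3-methylpent-2-enoyloxy]eudesma-4,11(13)-dien-12-oic acid | C=C(C(=O)O)[C@H]1CC2=C(C)[C@@H](OC(=O)/C=C(\C)CC)CC[C@]2(C)C[C@H]1OC(C)=O | intermediate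
30 | methyl 8β-acetoxy-3β-[(E)-3-methylpent-2-enoyloxy]eudesma-4,11(13)-dien-12-oate (CNP0118541.1) | C=C(C(=O)OC)[C@H]1CC2=C(C)[C@@H](OC(=O)/C=C(\C)CC)CC[C@]2(C)C[C@H]1OC(C)=O | target

Total step count: 21. Longest linear sequence: 21 steps from (R)-carvone 1 (fully linear; 9, 13 and 24 are purchased).

Steps most likely to fail

Step 9 (key step). Process at risk: bonding of the carbonyl carbon to the less substituted alkene carbon C1 in place of C10 (five/seven closure with hydrogen transfer from the C10 methyl); slow ring flip of the alkoxide, so that fragmentation overtakes the sigmatropic shift; or closure before the alkene has turned through the ring, which would give the C10 epimer. Fallback (annulation in place of the pericyclic cascade; sets out from 8, returns at 20): conjugate reduction of enone 8 (LiBH(s-Bu)3, then t-BuOH) would give the saturated ketone F1. Condensation with (R)-1-phenylethylamine (TsOH cat., PhMe, removal of water) would give the imine F2. Its secondary enamine tautomer would add to ethyl vinyl ketone on the α-face of C10 (auxiliary control, against the substrate's own axial preference), and aqueous AcOH would release the 1,5-diketone F3. NaOMe in MeOH would then close ring A by aldol condensation (Robinson annulation) and give enone 20, where steps 13 to 21 follow unchanged.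

Step 4. Process at risk: enolisation toward C6 in place of C8, or attack of the peracid on the enol ether bond, which would put the oxygen on C6 or C10; poor facial selectivity at C8 would also cost material. Fallback (oxidation of an isolated alkene in place of a dienol ether; sets out from 5, returns at 7): KOt-Bu in t-BuOH/THF would form the extended dienolate of 5 under equilibrating conditions, and a cold AcOH quench would protonate it at C10 to give the β,γ-unsaturated ketone F4. mCPBA at −20 °C would epoxidise its C8=C9 alkene anti to the C7 branch (the side-chain alkene is slowed by its allylic silyloxy group) to give the epoxy ketone F5. Et3N would open the epoxide by β-elimination from the C10 enolate and give 7.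

Step 10. Process at risk: loss of the C6 proton in place of the C4 proton (the Δ5 isomer), or ionisation at C5 followed by migration of a group from C10. Fallback (oxidise first, then eliminate; sets out from 17, returns at 19): allylic oxidation of 17 at C3, the only allylic CH2 of the ring alkene (CrO3, 3,5-dimethylpyrazole, CH2Cl2, −20 °C), would give the 5α-hydroxy-1-en-3-one F6. Its tertiary hydroxyl is then β to the ketone, so SOCl2/pyridine (or TsOH) can only eliminate through C4 and would give dienone 19 directly.

Further compounds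
F1 | step 9 | 9,10-dihydro derivative of 8 (10α-methyl, 8α-OTBS, 7β side chain) | C[C@@H]1C[C@H](O[Si](C)(C)C(C)(C)C)[C@H](CC1=O)C(=C)CO[Si](c1ccccc1)(c1ccccc1)C(C)(C)C
F2 | step 9 | (R)-1-phenylethylamine imine of F1 | C[C@@H]1C[C@H](O[Si](C)(C)C(C)(C)C)[C@H](CC1=N[C@H](C)c1ccccc1)C(=C)CO[Si](c1ccccc1)(c1ccccc1)C(C)(C)C
F3 | step 9 | 1,5-diketone: 10β-methyl-10α-(3-oxopentyl) ketone (8α-OTBS, 7β side chain) | CCC(=O)CC[C@]1(C)C[C@H](O[Si](C)(C)C(C)(C)C)[C@H](CC1=O)C(=C)CO[Si](c1ccccc1)(c1ccccc1)C(C)(C)C
F4 | step 4 | β,γ-unsaturated ketone from 5 (C8=C9, C10 epimers) | CC1C=C[C@H](CC1=O)C(=C)CO[Si](c1ccccc1)(c1ccccc1)C(C)(C)C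
F5 | step 4 | 8α,9α-epoxy ketone from F4 | CC1[C@@H]2O[C@@H]2[C@H](CC1=O)C(=C)CO[Si](c1ccccc1)(c1ccccc1)C(C)(C)C
F6 | step 10 | 5α-hydroxy-8α-(TBS-oxy)-12-(TBDPS-oxy)eudesma-1,11(13)-dien-3-one | C=C(CO[Si](c1ccccc1)(c1ccccc1)C(C)(C)C)[C@H]1C[C@@]2(O)[C@H](C)C(=O)C=C[C@]2(C)C[C@@H]1O[Si](C)(C)C(C)(C)C
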